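Ring positions are written as ring letter, hyphen, number (A-5 is carbon 5 of ring A). Labels without a hyphen (A1, A2 …) are compounds of the plans that were turned down.

## Analysis of the target

- The target is a 19-membered macrocyclic bis(bibenzyl). Four benzene rings are joined in a cycle by two diaryl ether oxygens and two CH2CH2 bridges, in the order ring A (catechol)–O–ring B (para-phenylene)–bridge 1–ring C (catechol)–O–ring D (meta-phenylene)–bridge 2–ring A.
- Ring A carries hydroxyls at A-1 and A-6, bridge 2 at A-3 and the ether oxygen at A-5. Ring C carries bridge 1 at C-1, hydroxyls at C-3 and C-4 and the ether oxygen at C-5. Ring B is substituted only at B-1 (oxygen) and B-4 (bridge 1), ring D only at D-1 (oxygen) and D-3 (bridge 2).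
- There is no stereocentre and no double bond outside the arenes, so nothing stereochemical has to be set or related; the only spatial question is whether the large ring closes.
- The sensitive groups are the two catechols, which oxidise easily to ortho-quinones in air, in base and in the presence of copper. They must stay masked until the last step.
- The difficulty lies in the two diaryl ether bonds. Each sits on an oxygen flanked by another oxygen substituent (A-5 next to A-6, C-5 next to C-4), so both are hindered, electron-rich coupling sites, and one of them must in addition close the macrocycle while five phenolic oxygens are kept apart.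
- The strategy rests on ring B. It is a plain para-disubstituted benzene with the crowded A-5 oxygen on B-1 and a carbon on B-4. B-1 and B-6 can therefore be placed on that oxygen as a two-carbon alkyne, and B-2 to B-5 supplied by a four-carbon diene that brings the B-4 carbon with it, so ring B is grown on the oxygen instead of being coupled to it.

## Retrosynthetic reasoning

**24 ⇒ 23.** The four catechol hydroxyls of target 24 are traced back to the four methyl ethers of macrocycle 23. Methyl ethers are the one phenol protection that survives organolithium, ylide, hydride, prolonged heating and copper catalysis alike, and a boron trihalide removes all four at once without touching diaryl ethers. The forward step has to cleave four aryl–OMe bonds and release the air-sensitive bis-catechol only at the very end.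

**23 ⇒ 22.** The macrocycle is opened at the C-5–O bond of the ring C–O–ring D ether, which leads to 22, a seco compound with a free D-1 hydroxyl and a bromine at C-5. This ether is chosen for the ring closure because its phenol partner has no ortho substituent and because the other ether is secured earlier without any coupling. Cutting a bridge instead would demand a second olefination-type macrocyclisation plus a reduction on the large ring. The forward reaction is an intramolecular copper-catalysed etherification under pseudo-dilution.

**22 ⇒ 21 ⇒ 20 ⇒ 17 + 18.** The D-1 hydroxyl of 22 is masked as the benzyl ether in 21. Bridge 1 is cut between its two carbons by way of stilbene 20, which comes from a Wittig reaction of phosphonium salt 17 with aldehyde 18. Aldehyde 18 is purchased and delivers ring C complete, with both methoxy groups and the bromine in place, so no aromatic substitution is needed on ring C. Two constraints follow for the forward direction. The alkene must be saturated without hydrogenolysis of the benzyl ether or the C–Br bond, which calls for a metal-free hydrogen-transfer reduction. The benzyl ether must then be removed without a palladium hydrogenolysis that would also take the bromine, which calls for Lewis-acid cleavage with a cation scavenger.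

**17 ⇒ 16 ⇒ 15.** The phosphonium salt 17 is taken back through benzylic alcohol 16 to methyl ester 15. The ester carbon on B-4 becomes the first carbon of bridge 1. Putting the ylide on the large fragment lets ring C enter as the commercial aldehyde and saves the steps of making a ring C phosphonium salt.

**15 ⇒ 12 + 13 (key disconnection).** Ring B of 15 is cut at the B-1/B-2 and B-5/B-6 bonds. That leaves the ethynyl ether 12, in which the A-5 oxygen already carries B-1 and B-6, and methyl coumalate 13, which supplies B-2 to B-5 and the ester on B-4. The cut is made here because it removes the hindered A-5–O–B-1 coupling altogether: the oxygen–carbon bond is made on a small linear electrophile, and the arene is then built around it. The forward reaction must be a regioselective (4+2) cycloaddition followed by cycloreversion that expels the lactone bridge. The alkyne oxidation level is essential. An aryl vinyl ether would give a dihydroarene that aromatises by expelling the phenol, and the ether would be lost.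

**12 ⇒ 9 ⇒ 6 + 7.** The ethynyl ether 12 is traced through the dichlorovinyl ether 9 to phenol 6 and trichloroethylene 7. Compound 7 acts, by way of dichloroacetylene 8, as a two-carbon electrophile that adds the phenoxide regardless of ortho substituents. Elimination and halogen–metal exchange on 9 (through 10 and 11) then give the alkyne. The benzyl ether on ring D is chosen because it withstands these basic steps.

**6 ⇒ 5 ⇒ 2 + 3; 2 ⇒ 1.** Bridge 2 is cut between its carbons by way of stilbene 5, from a Wittig reaction of phosphonium salt 2 (from benzylic bromide 1) with aldehyde 3. Aldehyde 3 brings the complete oxygenation of ring A, with the A-5 oxygen as the only free hydroxyl, so the oxygens never have to be differentiated. Its hydroxyl is meta to the formyl group, so its phenoxide does not deactivate the aldehyde and no protection is planned. The reduction of 5 to 6 must again spare the benzyl ether.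

## Alternatives that were turned down

**Alternative 1:** The A-5–O–B-1 ether is traced back to an ester, the 20-membered aryl benzoate macrolactone A1, in which a carbonyl carbon sits between the ring A oxygen and B-1.
- Forward key step: zerovalent nickel inserts into the acyl–oxygen bond of A1, the acyl nickel species loses its carbonyl group, and reductive elimination of aryl and aryloxide contracts the ring to the 19-membered ether A2, which is the same compound as 23.
- For it: the ring is closed by macrolactonisation, and esterification of a hindered phenol is far more dependable than any macro-etherification. On ring closure this plan is stronger than the chosen one.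
- Against it: decarbonylative ether formation works best when the acyl part is an azine or otherwise activated. A1 is the poorest case, a plain benzoate with an electron-rich, ortho-substituted aryloxide. Oxidative addition would need very high temperature, and carbon–oxygen reductive elimination from divalent nickel is slow. The aryloxide can leave the metal, which would give ring-opened or oligomeric material. All of this would happen in the last skeleton-forming step, on the most valuable intermediate.
- Comparison: step counts are similar, since both bridges and the other ether are still needed. The chosen strategy offers in place of the easier ring closure an uncertain step that comes early (step 6), on an acyclic compound, needs only heat, and can be replaced by a conventional coupling without redesign.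

**Alternative 2:** Ring A itself is dismantled into the furan A3, 3-(4-bromophenoxy)-4-methoxyfuran, and methyl propiolate A4.
- Forward key step: a normal-demand Diels–Alder reaction forms the A-3/A-4 and A-1/A-2 bonds, and acid opens the oxygen bridge of the adduct so that the bridge oxygen becomes the A-1 hydroxyl of methyl 3-(4-bromophenoxy)-5-hydroxy-4-methoxybenzoate A5.
- For it: one operation gives a fully differentiated trioxygenated ring A with an ester for bridge 2 and a bromide handle on ring B, and electron-rich dioxyfurans react readily with propiolates. On differentiating A-1 from A-6 this plan is stronger, but the target has both as free hydroxyls, so the advantage is not used.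
- Against it: the crowded ether is not avoided, only moved. A3 needs an aryl ether on a 3-furanol, whose keto tautomer makes O-arylation difficult. The direction of bridge opening depends on the small difference in donor strength between methoxy and aryloxy; the wrong direction gives the isomer with the hydroxyl ortho to the ester. After A5, both bridges, the second ether and the macrocyclisation all remain.
- Comparison: ring A can be bought with the right pattern (compound 3), so this plan spends its key step on the ring that needs it least and is longer overall. The chosen strategy uses its cycloaddition on ring B, the ring whose attachment is the real problem.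

**Alternative 3:** The A-1 and C-3 hydroxyls are removed, which leaves the macrocyclic bis(O-aryl diethylcarbamate) A6.
- Forward key step: A6 is lithiated twice ortho to the carbamates (each has only one free ortho position, A-1 and C-3), and borylation followed by oxidation gives the dihydroxy bis(carbamate) A7.
- For it: rings A and C would come from cheaper, less oxygenated arenes, both catechols are completed in one operation, and no methyl ethers have to be cleaved. On these points this plan is as strong or stronger.
- Against it: anionic ortho-Fries rearrangement of the lithiated carbamates competes unless the temperature is kept very low. Double metalation of a large, poorly soluble macrocycle needs excess strong base, which can also attack positions ortho to the diaryl ether oxygens on rings B and D and the benzylic bridge positions. A7 is a pair of monoprotected catechols prone to carbamoyl migration, and carbamate removal needs hydride or hot hydroxide on an oxidation-prone polyphenol. The two hindered diaryl ethers still have to be made next to an oxygen substituent.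
- Comparison: this plan stakes the end of the synthesis on a double C–H functionalisation of the macrocycle. The chosen strategy carries every oxygen from purchased aldehydes, solves one of the two ether problems by construction, and ends with a routine demethylation.

Key step: step 6

Remark on the chemistry: the two Wittig products (5 and 20) are expected as E/Z mixtures and are drawn without alkene geometry, because both isomers converge in the following reduction.

## Route

Step 1
Reactants: 1 1-(benzyloxy)-3-(bromomethyl)benzene
Product: 2 [3-(benzyloxy)benzyl]triphenylphosphonium bromide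
Conditions: PPh3, toluene, 110 °C
Reagents that add atoms: triphenylphosphine, c1ccc(cc1)P(c1ccccc1)c1ccccc1
Why: SN2 quaternisation of a primary benzylic bromide by triphenylphosphine; the salt should precipitate from toluene.

Step 2
Reactants: 2 [3-(benzyloxy)benzyl]triphenylphosphonium bromide; 3 3-hydroxy-4,5-dimethoxybenzaldehyde
Product: 5 5-{2-[3-(benzyloxy)phenyl]ethenyl}-2,3-dimethoxyphenol (E/Z mixture), via phosphorus ylide 4 (not isolated)
Conditions: KOtBu (2.3 equiv), THF, 0 °C → rt; then 1 M HCl
Reagents that add atoms: none
Why: Wittig olefination with a semi-stabilised benzylic ylide; the extra equivalent of base holds the phenol as its phenoxide, which is meta to the formyl group and therefore does not deactivate it by resonance.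

Step 3
Reactants: 5 5-{2-[3-(benzyloxy)phenyl]ethenyl}-2,3-dimethoxyphenol (E/Z mixture)
Product: 6 5-{2-[3-(benzyloxy)phenyl]ethyl}-2,3-dimethoxyphenol
Conditions: TsNHNH2, NaOAc, DME/H2O, reflux
Reagents that add atoms: none
Why: Diimide reduction; concerted syn transfer of H2 to the disubstituted alkene leaves the benzyl ether and the arenes untouched, which catalytic hydrogenation over palladium would not.

Step 4
Reactants: 6 5-{2-[3-(benzyloxy)phenyl]ethyl}-2,3-dimethoxyphenol; 7 trichloroethylene
Product: 9 5-{2-[3-(benzyloxy)phenyl]ethyl}-1-{[(E)-1,2-dichloroethenyl]oxy}-2,3-dimethoxybenzene, via dichloroacetylene 8 (not isolated)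
Conditions: K2CO3, DMF, 70 °C
Reagents that add atoms: none
Why: Base-induced loss of HCl from 7 gives 8, to which the phenoxide adds; anti protonation gives the (E)-dichlorovinyl ether, and the small linear electrophile is indifferent to the ortho-methoxy group.

Step 5
Reactants: 9 5-{2-[3-(benzyloxy)phenyl]ethyl}-1-{[(E)-1,2-dichloroethenyl]oxy}-2,3-dimethoxybenzene
Product: 12 5-{2-[3-(benzyloxy)phenyl]ethyl}-1-(ethynyloxy)-2,3-dimethoxybenzene, via chloroethynyl ether 10 (not isolated), via lithium aryloxyacetylide 11 (not isolated)
Conditions: n-BuLi (2.5 equiv), Et2O, −78 → −40 °C; then H2O, −78 °C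
Reagents that add atoms: none
Why: Deprotonation and β-elimination give chloroalkyne 10, chlorine–lithium exchange gives acetylide 11, and cold protonation gives the terminal ynol ether (elimination–metalation route to aryl alkynyl ethers); at −78 °C the benzyl ether is not metalated.

Step 6
Reactants: 12 5-{2-[3-(benzyloxy)phenyl]ethyl}-1-(ethynyloxy)-2,3-dimethoxybenzene; 13 methyl coumalate (methyl 2-oxo-2H-pyran-5-carboxylate)
Product: 15 methyl 4-(5-{2-[3-(benzyloxy)phenyl]ethyl}-2,3-dimethoxyphenoxy)benzoate, via bridged bicyclic lactone 14 (not isolated)
Conditions: 13 (1.5 equiv), toluene, 110 °C, sealed tube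
Reagents that add atoms: none
Why: Inverse-electron-demand Diels–Alder reaction followed by retro-Diels–Alder loss of CO2: the donor orbital of the aryloxyalkyne, largest on its terminal carbon, meets the acceptor orbital of the pyrone, largest at position 6 (β to the ester and vinylogous to the lactone carbonyl). The terminal carbon therefore bonds to position 6 and the oxygen-bearing carbon to position 3, giving lactone 14, a 2-oxabicyclo[2.2.2]octa-5,7-dien-3-one. At the reaction temperature 14 should expel CO2 by cycloreversion, and the six remaining carbons are benzene ring B with the ester para to the ether. The closest known reaction type is the conversion of methyl coumalate with ynamines, ketene acetals and terminal alkynes into para-substituted benzoates. Ring B is closed by an intermolecular (4+2) cycloaddition that forms the B-1/B-2 and B-5/B-6 bonds from two components, not by cyclisation of a chain, so no chain ring-closure mode applies. No stereocentre remains, since the two bridgehead centres of 14 vanish on aromatisation. The step needs para regioselectivity, which the matched polarisation of both partners and the unhindered terminal alkyne carbon secure, and it needs the alkyne oxidation level, because an enol ether adduct would aromatise by expelling the phenol. The benzyl ether, the methyl ethers and the ester are inert to neutral heating.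

Step 7
Reactants: 15 methyl 4-(5-{2-[3-(benzyloxy)phenyl]ethyl}-2,3-dimethoxyphenoxy)benzoate
Product: 16 [4-(5-{2-[3-(benzyloxy)phenyl]ethyl}-2,3-dimethoxyphenoxy)phenyl]methanol
Conditions: LiAlH4, THF, 0 °C; then H2O/NaOH work-up
Reagents that add atoms: none
Why: Hydride reduction of an aryl ester to the benzylic alcohol; ethers are untouched.

Step 8
Reactants: 16 [4-(5-{2-[3-(benzyloxy)phenyl]ethyl}-2,3-dimethoxyphenoxy)phenyl]methanol
Product: 17 [4-(5-{2-[3-(benzyloxy)phenyl]ethyl}-2,3-dimethoxyphenoxy)benzyl]triphenylphosphonium bromide
Conditions: PPh3·HBr, MeCN, reflux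
Reagents that add atoms: triphenylphosphine hydrobromide, Br.c1ccc(cc1)P(c1ccccc1)c1ccccc1
Why: Direct conversion of a benzylic alcohol into its phosphonium salt; protonation and ionisation are eased by the para-aryloxy group, and the phosphine captures the benzylic electrophile before it can alkylate an arene.

Step 9
Reactants: 17 [4-(5-{2-[3-(benzyloxy)phenyl]ethyl}-2,3-dimethoxyphenoxy)benzyl]triphenylphosphonium bromide; 18 3-bromo-4,5-dimethoxybenzaldehyde
Product: 20 5-{2-[3-(benzyloxy)phenyl]ethyl}-1-{4-[2-(3-bromo-4,5-dimethoxyphenyl)ethenyl]phenoxy}-2,3-dimethoxybenzene (E/Z mixture), via phosphorus ylide 19 (not isolated)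
Conditions: KOtBu, THF, 0 °C → rt
Reagents that add atoms: none
Why: Wittig olefination of an aryl aldehyde with a semi-stabilised ylide; the aryl bromide and all ethers are inert to the ylide and to KOtBu at this temperature.

Step 10
Reactants: 20 5-{2-[3-(benzyloxy)phenyl]ethyl}-1-{4-[2-(3-bromo-4,5-dimethoxyphenyl)ethenyl]phenoxy}-2,3-dimethoxybenzene (E/Z mixture)
Product: 21 5-{2-[3-(benzyloxy)phenyl]ethyl}-1-{4-[2-(3-bromo-4,5-dimethoxyphenyl)ethyl]phenoxy}-2,3-dimethoxybenzene
Conditions: TsNHNH2, NaOAc, DME/H2O, reflux
Reagents that add atoms: none
Why: Diimide reduction saturates the stilbene without a metal catalyst, so neither the C–Br bond nor the benzyl ether is cleaved.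

Step 11
Reactants: 21 5-{2-[3-(benzyloxy)phenyl]ethyl}-1-{4-[2-(3-bromo-4,5-dimethoxyphenyl)ethyl]phenoxy}-2,3-dimethoxybenzene
Product: 22 3-[2-(3-{4-[2-(3-bromo-4,5-dimethoxyphenyl)ethyl]phenoxy}-4,5-dimethoxyphenyl)ethyl]phenol
Conditions: BCl3, C6HMe5, CH2Cl2, −78 °C; then H2O
Reagents that add atoms: none
Why: Lewis-acid debenzylation with pentamethylbenzene as a non-basic benzyl cation scavenger; at −78 °C aryl benzyl ethers are cleaved much faster than aryl methyl ethers, and the aryl bromide, which hydrogenolysis would endanger, is not affected.

Step 12
Reactants: 22 3-[2-(3-{4-[2-(3-bromo-4,5-dimethoxyphenyl)ethyl]phenoxy}-4,5-dimethoxyphenyl)ethyl]phenol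
Product: 23 macrocyclic tetra-O-methyl ether of the target (19-membered ring, methoxy groups at A-1, A-6, C-3 and C-4)
Conditions: CuI (20 mol %), N,N-dimethylglycine·HCl, Cs2CO3, 1,4-dioxane, 100 °C, syringe-pump addition (about 3 mM)
Reagents that add atoms: none
Why: Intramolecular Ullmann diaryl ether synthesis with amino-acid-ligated monovalent copper, conditions that accept ortho-alkoxy aryl bromides; the only phenol is unhindered, and slow addition keeps ring closure ahead of oligomerisation.

Step 13
Reactants: 23 macrocyclic tetra-O-methyl ether of the target
Product: 24 target compound CNP0511668.0 (hydroxyls at A-1, A-6, C-3 and C-4)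
Conditions: BBr3 (excess), CH2Cl2, −78 °C → rt; then H2O, under argon
Reagents that add atoms: none
Why: Boron tribromide cleavage of the four aryl methyl ethers by bromide attack at methyl; diaryl ether bonds are not cleaved, and the bis-catechol is released only in this last step and worked up with exclusion of air.

## Compound list

1 | 1-(benzyloxy)-3-(bromomethyl)benzene (3-benzyloxybenzyl bromide) | BrCc1cccc(OCc2ccccc2)c1 | starting material
2 | [3-(benzyloxy)benzyl]triphenylphosphonium bromide | [Br-].c1ccc(cc1)[P+](Cc1cccc(OCc2ccccc2)c1)(c1ccccc1)c1ccccc1 | intermediate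
3 | 3-hydroxy-4,5-dimethoxybenzaldehyde | COc1cc(C=O)cc(O)c1OC | starting material
4 | [3-(benzyloxy)benzylidene]triphenylphosphorane (not isolated) | c1ccc(cc1)P(=Cc1cccc(OCc2ccccc2)c1)(c1ccccc1)c1ccccc1 | intermediate
5 | 5-{2-[3-(benzyloxy)phenyl]ethenyl}-2,3-dimethoxyphenol (E/Z mixture) | COc1cc(C=Cc2cccc(OCc3ccccc3)c2)cc(O)c1OC | intermediate
6 | 5-{2-[3-(benzyloxy)phenyl]ethyl}-2,3-dimethoxyphenol | COc1cc(CCc2cccc(OCc3ccccc3)c2)cc(O)c1OC | intermediate
7 | trichloroethylene | ClC=C(Cl)Cl | starting material
8 | dichloroacetylene (not isolated) | ClC#CCl | intermediate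
9 | 5-{2-[3-(benzyloxy)phenyl]ethyl}-1-{[(E)-1,2-dichloroethenyl]oxy}-2,3-dimethoxybenzene | Cl/C=C(/Cl)Oc1cc(CCc2cccc(OCc3ccccc3)c2)cc(OC)c1OC | intermediate
10 | 5-{2-[3-(benzyloxy)phenyl]ethyl}-1-[(chloroethynyl)oxy]-2,3-dimethoxybenzene (not isolated) | ClC#COc1cc(CCc2cccc(OCc3ccccc3)c2)cc(OC)c1OC | intermediate
11 | lithium (5-{2-[3-(benzyloxy)phenyl]ethyl}-2,3-dimethoxyphenoxy)acetylide (not isolated) | [Li]C#COc1cc(CCc2cccc(OCc3ccccc3)c2)cc(OC)c1OC | intermediate
12 | 5-{2-[3-(benzyloxy)phenyl]ethyl}-1-(ethynyloxy)-2,3-dimethoxybenzene | C#COc1cc(cc(OC)c1OC)CCc1cccc(OCc2ccccc2)c1 | intermediate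
13 | methyl coumalate (methyl 2-oxo-2H-pyran-5-carboxylate) | COC(=O)C1=COC(=O)C=C1 | starting material
14 | methyl 5-(5-{2-[3-(benzyloxy)phenyl]ethyl}-2,3-dimethoxyphenoxy)-3-oxo-2-oxabicyclo[2.2.2]octa-5,7-diene-7-carboxylate (racemic, not isolated) | COC(=O)C1=CC2C(=O)OC1C=C2Oc1cc(CCc2cccc(OCc3ccccc3)c2)cc(OC)c1OC | intermediate
15 | methyl 4-(5-{2-[3-(benzyloxy)phenyl]ethyl}-2,3-dimethoxyphenoxy)benzoate | COC(=O)c1ccc(cc1)Oc1cc(cc(OC)c1OC)CCc1cccc(OCc2ccccc2)c1 | intermediate
16 | [4-(5-{2-[3-(benzyloxy)phenyl]ethyl}-2,3-dimethoxyphenoxy)phenyl]methanol | OCc1ccc(cc1)Oc1cc(cc(OC)c1OC)CCc1cccc(OCc2ccccc2)c1 | intermediate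
17 | [4-(5-{2-[3-(benzyloxy)phenyl]ethyl}-2,3-dimethoxyphenoxy)benzyl]triphenylphosphonium bromide | [Br-].c1ccc(cc1)[P+](Cc1ccc(cc1)Oc1cc(cc(OC)c1OC)CCc1cccc(OCc2ccccc2)c1)(c1ccccc1)c1ccccc1 | intermediate
18 | 3-bromo-4,5-dimethoxybenzaldehyde | COc1cc(C=O)cc(Br)c1OC | starting material
19 | [4-(5-{2-[3-(benzyloxy)phenyl]ethyl}-2,3-dimethoxyphenoxy)benzylidene]triphenylphosphorane (not isolated) | c1ccc(cc1)P(=Cc1ccc(cc1)Oc1cc(cc(OC)c1OC)CCc1cccc(OCc2ccccc2)c1)(c1ccccc1)c1ccccc1 | intermediate
20 | 5-{2-[3-(benzyloxy)phenyl]ethyl}-1-{4-[2-(3-bromo-4,5-dimethoxyphenyl)ethenyl]phenoxy}-2,3-dimethoxybenzene (E/Z mixture) | COc1cc(C=Cc2ccc(cc2)Oc2cc(cc(OC)c2OC)CCc2cccc(OCc3ccccc3)c2)cc(Br)c1OC | intermediate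
21 | 5-{2-[3-(benzyloxy)phenyl]ethyl}-1-{4-[2-(3-bromo-4,5-dimethoxyphenyl)ethyl]phenoxy}-2,3-dimethoxybenzene | COc1cc(CCc2ccc(cc2)Oc2cc(cc(OC)c2OC)CCc2cccc(OCc3ccccc3)c2)cc(Br)c1OC | intermediate
22 | 3-[2-(3-{4-[2-(3-bromo-4,5-dimethoxyphenyl)ethyl]phenoxy}-4,5-dimethoxyphenyl)ethyl]phenol | COc1cc(CCc2ccc(cc2)Oc2cc(cc(OC)c2OC)CCc2cccc(O)c2)cc(Br)c1OC | intermediate
23 | macrocyclic tetra-O-methyl ether of the target | COc1cc2cc(c1OC)Oc1ccc(cc1)CCc1cc(OC)c(OC)c(c1)Oc1cccc(c1)CC2 | intermediate
24 | CNP0511668.0 (macrocyclic bis(bibenzyl) bis-catechol; no stereocentre) | Oc1cc2cc(c1O)Oc1ccc(cc1)CCc1cc(O)c(O)c(c1)Oc1cccc(c1)CC2 | target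

## Step count and least certain steps

Total: 13 steps. Longest linear sequence: 13 steps (1 → 24); compounds 3, 7, 13 and 18 are purchased and enter directly.

**Step 6 (key step).** An aryloxyalkyne is a weaker donor than an ynamine or a ketene acetal, so thermal oligomerisation or adventitious hydration of the terminal ynol ether may outrun the cycloaddition. A loss of regiocontrol is less likely, because both partners are polarised in the same sense. Fallback: ring B would be coupled instead of grown. Setting out from phenol 6, a Chan–Lam etherification with 4-(methoxycarbonyl)phenylboronic acid (Cu(OAc)2, pyridine, 4 Å molecular sieves, CH2Cl2, air, room temperature) forms the same diaryl ether and comes back to the route at 15. The ortho-methoxy group is tolerated by this divalent-copper coupling, and no new intermediate arises.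

**Step 5.** The terminal ynol ether may be lost by hydration or polymerisation during work-up and concentration. Fallback: setting out from 9, acetylide 11 would be generated as in step 5 but silylated in the flask with Me3SiCl, giving the storable silyl ynol ether {[5-{2-[3-(benzyloxy)phenyl]ethyl}-2,3-dimethoxyphenoxy]ethynyl}trimethylsilane F1. Heating F1 with 13 (xylene, 140 °C) should give, with the same orientation and loss of CO2, methyl 4-(5-{2-[3-(benzyloxy)phenyl]ethyl}-2,3-dimethoxyphenoxy)-3-(trimethylsilyl)benzoate F2. Protodesilylation of this arylsilane, activated by the ortho aryloxy group (CF3CO2H, CH2Cl2, room temperature), comes back to the route at 15.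

**Step 12.** Oxidative addition of the electron-rich, ortho-methoxy aryl bromide to copper may be slow, so that intermolecular coupling to oligomers and reductive loss of bromine compete with ring closure. Fallback: the aryl partner would be turned into the nucleophile and the ether bond formed oxidatively at room temperature. Setting out from 22, Miyaura borylation (B2pin2, PdCl2(dppf), KOAc, dioxane, 80 °C) gives the pinacol boronate of 22 (pinacolatoboryl group in place of bromine) F3. Transesterification with diethanolamine and hydrolysis with dilute HCl give the free arylboronic acid F4. An intramolecular Chan–Lam coupling (Cu(OAc)2, pyridine, 4 Å molecular sieves, CH2Cl2, air, high dilution) closes the same C-5–O bond and comes back at 23.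

**Step 11.** BCl3 may begin to cleave the methyl ethers that are flanked by two oxygens, or incomplete scavenging may let the benzyl cation alkylate an electron-rich ring. Either would spoil the single-phenol selectivity that step 12 needs. Fallback: the benzyl group would be removed before bromine enters the molecule. Setting out from 16, hydrogenolysis (H2, Pd/C, EtOAc) gives the phenol alcohol 3-(2-{3-[4-(hydroxymethyl)phenoxy]-4,5-dimethoxyphenyl}ethyl)phenol F5. PPh3·HBr in MeCN gives its phosphonium bromide F6. A Wittig reaction with 18 (KOtBu, 2.2 equiv, THF) gives the bromo stilbene phenol F7 as an E/Z mixture, and diimide reduction (TsNHNH2, NaOAc) comes back to the route at 22.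

**Step 2.** The potassium phenoxide of 3 may be poorly soluble, and proton exchange with the ylide may stall the olefination. Fallback: the hydroxyl would be masked. Setting out from 3, silylation (TBSCl, imidazole, DMF) gives 3-(tert-butyldimethylsilyloxy)-4,5-dimethoxybenzaldehyde F8. A Wittig reaction with ylide 4 gives the silyl stilbene F9, diimide reduction gives the silyl bibenzyl F10, and fluoride (Bu4NF, THF) comes back to the route at 6.

## Further compounds

F0 | step 6 | none | none
F1 | step 5 | {[5-{2-[3-(benzyloxy)phenyl]ethyl}-2,3-dimethoxyphenoxy]ethynyl}trimethylsilane | C[Si](C)(C)C#COc1cc(CCc2cccc(OCc3ccccc3)c2)cc(OC)c1OC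
F2 | step 5 | methyl 4-(5-{2-[3-(benzyloxy)phenyl]ethyl}-2,3-dimethoxyphenoxy)-3-(trimethylsilyl)benzoate | COC(=O)c1ccc(Oc2cc(CCc3cccc(OCc4ccccc4)c3)cc(OC)c2OC)c(c1)[Si](C)(C)C
F3 | step 12 | pinacol boronate of 22: 3-{2-[3-(4-{2-[3,4-dimethoxy-5-(4,4,5,5-tetramethyl-1,3,2-dioxaborolan-2-yl)phenyl]ethyl}phenoxy)-4,5-dimethoxyphenyl]ethyl}phenol | COc1cc(CCc2ccc(cc2)Oc2cc(cc(OC)c2OC)CCc2cccc(O)c2)cc(B2OC(C)(C)C(C)(C)O2)c1OC
F4 | step 12 | {5-[2-(4-{5-[2-(3-hydroxyphenyl)ethyl]-2,3-dimethoxyphenoxy}phenyl)ethyl]-2,3-dimethoxyphenyl}boronic acid | COc1cc(CCc2ccc(cc2)Oc2cc(cc(OC)c2OC)CCc2cccc(O)c2)cc(B(O)O)c1OC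
F5 | step 11 | 3-(2-{3-[4-(hydroxymethyl)phenoxy]-4,5-dimethoxyphenyl}ethyl)phenol | OCc1ccc(cc1)Oc1cc(cc(OC)c1OC)CCc1cccc(O)c1
F6 | step 11 | (4-{5-[2-(3-hydroxyphenyl)ethyl]-2,3-dimethoxyphenoxy}benzyl)triphenylphosphonium bromide | [Br-].Oc1cccc(CCc2cc(OC)c(OC)c(Oc3ccc(C[P+](c4ccccc4)(c4ccccc4)c4ccccc4)cc3)c2)c1
F7 | step 11 | 3-[2-(3-{4-[2-(3-bromo-4,5-dimethoxyphenyl)ethenyl]phenoxy}-4,5-dimethoxyphenyl)ethyl]phenol (E/Z mixture) | COc1cc(C=Cc2ccc(cc2)Oc2cc(cc(OC)c2OC)CCc2cccc(O)c2)cc(Br)c1OC
F8 | step 2 | 3-(tert-butyldimethylsilyloxy)-4,5-dimethoxybenzaldehyde | COc1cc(C=O)cc(O[Si](C)(C)C(C)(C)C)c1OC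
F9 | step 2 | (5-{2-[3-(benzyloxy)phenyl]ethenyl}-2,3-dimethoxyphenoxy)(tert-butyl)dimethylsilane (E/Z mixture) | COc1cc(C=Cc2cccc(OCc3ccccc3)c2)cc(O[Si](C)(C)C(C)(C)C)c1OC
F10 | step 2 | (5-{2-[3-(benzyloxy)phenyl]ethyl}-2,3-dimethoxyphenoxy)(tert-butyl)dimethylsilane | COc1cc(CCc2cccc(OCc3ccccc3)c2)cc(O[Si](C)(C)C(C)(C)C)c1OC
A1 | alternative 1 | 20-membered aryl benzoate macrolactone (carbonyl between the ring A oxygen and B-1) | COc1cc2cc(c1OC)OC(=O)c1ccc(cc1)CCc1cc(OC)c(OC)c(c1)Oc1cccc(c1)CC2
A2 | alternative 1 | tetra-O-methyl ether of the target (identical with 23) | COc1cc2cc(c1OC)Oc1ccc(cc1)CCc1cc(OC)c(OC)c(c1)Oc1cccc(c1)CC2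
A3 | alternative 2 | 3-(4-bromophenoxy)-4-methoxyfuran | COc1cocc1Oc1ccc(Br)cc1
A4 | alternative 2 | methyl propiolate | C#CC(=O)OC
A5 | alternative 2 | methyl 3-(4-bromophenoxy)-5-hydroxy-4-methoxybenzoate | COC(=O)c1cc(O)c(OC)c(c1)Oc1ccc(Br)cc1
A6 | alternative 3 | macrocyclic bis(O-aryl diethylcarbamate) lacking the A-1 and C-3 hydroxyls | CCN(CC)C(=O)Oc1ccc2cc1Oc1ccc(cc1)CCc1ccc(OC(=O)N(CC)CC)c(c1)Oc1cccc(c1)CC2
A7 | alternative 3 | macrocyclic bis(carbamate) with hydroxyls at A-1 and C-3 | Oc1cc2cc(c1OC(=O)N(CC)CC)Oc1ccc(cc1)CCc1cc(O)c(OC(=O)N(CC)CC)c(c1)Oc1cccc(c1)CC2
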